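**Plan**

- Retrosynthesis: cut the two isovalerate C–O bonds and the lactone C12–O8 bond, then C10–C14 (methyl from an enol triflate), then C2–C3 while C5–C10 is re-formed (retro-[3,3], ten-membered ring back to a cyclohexane), then C10–C1 (vinyl), C4–C3 and C5–C4 (enol-ether arm), and last C6–C7 and C8–C9 (Diels–Alder).
- Enabling feature: in the ten-membered ring, C10=C1–C2–C3–C4=C5 is a 1,5-diene whose C2–C3 bond lies opposite C5–C10. It maps onto a trans-1-vinyl-2-alkenylcyclohexanol made of C5 to C10, whose C10 oxygen is later exchanged for the C14 methyl.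
- Forward order: six-membered ring by Diels–Alder (step 2), a temporary γ-lactone from O10 to C15 (step 14), ring expansion six to ten (step 18), α-methylene-γ-lactone last (step 23).
- Stereochemistry: C7/C8 trans from the E dienophile, absolute configuration by lipase resolution. C6 is relayed from C8 through a C10-alcohol-directed epoxidation. C5 and C10 (both transient) come from axial protonation and equatorial vinyl addition. C3 and both ring alkenes come from the chair oxy-Cope of an E enol ether, and C14 enters with retention.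

Key step: step 18

Convention: every intermediate carries the germacrane numbers of the target (the cyclohexane is C5 to C10); β is the ring face of the C7 side chain, α the opposite face; TBS = tert-butyldimethylsilyl, TES = triethylsilyl, PMB = p-methoxybenzyl.

Assumption: the lipase of step 4 acylates the 8R carbinol faster (C7 as large, C9 as medium substituent of the empirical model for secondary alcohols), so the 8S alcohol is the recovered enantiomer.

**Route**

Step 1
Reactants: 1 methyl propiolate; 2 acetic acid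
Product: 3 methyl (E)-3-acetoxyprop-2-enoate
Conditions: DABCO (cat.), CH2Cl2, 0 °C to rt
Reagents that add atoms: none
Why: Amine-catalysed conjugate addition (oxa-Michael) of the carboxylic acid to the ynoate gives the β-acyloxy acrylate, and reversible addition under these conditions leads to the more stable E isomer.

Step 2
Reactants: 3 methyl (E)-3-acetoxyprop-2-enoate; 4 (E)-1-methoxy-3-(trimethylsilyloxy)buta-1,3-diene
Product: 5 racemic methyl 6-acetoxy-2-methoxy-4-(trimethylsilyloxy)cyclohex-3-ene-1-carboxylate (C7/C8 trans; both C6 epimers)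
Conditions: toluene, 110 °C, sealed tube
Reagents that add atoms: none
Why: Thermal Diels–Alder reaction of the electron-rich diene joins its CH2 terminus to the acetoxy-bearing β-carbon (C9–C8) and its methoxy-bearing terminus to the ester-bearing carbon (C6–C7), and suprafacial addition to the E dienophile makes C7 and C8 trans; the C6 methoxy centre is lost in step 3 and the adduct is racemic.

Step 3
Reactants: 5 racemic Diels–Alder adduct; 6 (trimethylsilyl)methylmagnesium chloride
Product: 8 racemic (4R*,5S*)-5-hydroxy-4-[3-(trimethylsilyl)prop-1-en-2-yl]cyclohex-2-en-1-one, via bis(silylmethyl) carbinol 7 (not isolated)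
Conditions: CeCl3, THF, −78 °C to rt; then 0.5 M HCl, THF, 0 °C
Reagents that add atoms: none
Why: The weakly basic reagent Me3SiCH2CeCl2 adds twice to the methyl ester without enolising it (and cleaves the acetate), acid then triggers Peterson elimination to the 2-substituted allylsilane and at the same time hydrolyses the silyl enol ether and eliminates methanol (E1cB) to the enone, leaving C7 and C8 untouched.

Step 4
Reactants: 8 racemic hydroxy enone
Product: 9 (4R,5S)-5-hydroxy-4-[3-(trimethylsilyl)prop-1-en-2-yl]cyclohex-2-en-1-one (7R,8S; recovered enantiomer)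
Conditions: lipase PS (Burkholderia cepacia), vinyl acetate, t-BuOMe, 30 °C, stopped beyond half conversion
Reagents that add atoms: none
Why: Lipase-catalysed kinetic resolution by acyl transfer should consume the (4S,5R)-alcohol (the 8R carbinol that fits the empirical model), so that the (4R,5S)-alcohol is recovered enantiomerically enriched and fixes the absolute configuration of all later compounds.

Step 5
Reactants: 9 (4R,5S)-hydroxy enone allylsilane
Product: 11 (4R,5S)-5-hydroxy-4-(3-hydroxyprop-1-en-2-yl)cyclohex-2-en-1-one, via epoxysilane 10 (not isolated)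
Conditions: mCPBA, NaHCO3, CH2Cl2, 0 °C; then AcOH, THF/H2O, rt
Reagents that add atoms: mCPBA (3-chloroperoxybenzoic acid), SMILES OOC(=O)c1cccc(Cl)c1
Why: Prilezhaev epoxidation is selective for the nucleophilic allylsilane alkene over the enone, and acid opens the epoxysilane with loss of the β-silyl group (Peterson-type elimination) to the transposed 2-substituted allylic alcohol, which is the same side chain with CH2OH in place of CH2SiMe3.

Step 6
Reactants: 11 enone diol
Product: 12 (4R,5S)-5-(TBS-oxy)-4-[3-(TBS-oxy)prop-1-en-2-yl]cyclohex-2-en-1-one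
Conditions: TBSCl, imidazole, DMF, rt
Reagents that add atoms: tert-butyldimethylsilyl chloride, SMILES CC(C)(C)[Si](C)(C)Cl
Why: Standard silylation of the primary and the secondary alcohol protects O12 and O8 with the more robust of the two silyl groups used, so that they can be released together late in the route.

Step 7
Reactants: 12 bis-silyl enone
Product: 13 (4R,5S)-2-iodo-5-(TBS-oxy)-4-[3-(TBS-oxy)prop-1-en-2-yl]cyclohex-2-en-1-one
Conditions: I2, pyridine/CH2Cl2, rt
Reagents that add atoms: iodine, SMILES II
Why: α-Iodination of the cyclohexenone through reversible conjugate addition of pyridine, iodination of the enolate and elimination gives the 2-iodo enone, the isolated 1,1-disubstituted alkene being unaffected by reversible iodonium formation.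

Step 8
Reactants: 13 iodo enone; 14 methyl bromoacetate
Product: 15 methyl 2-[(3R,4S)-6-oxo-4-(TBS-oxy)-3-[3-(TBS-oxy)prop-1-en-2-yl]cyclohex-1-en-1-yl]acetate
Conditions: Zn, THF (forms BrZnCH2CO2Me from 14); Pd(PPh3)4 (cat.), THF, rt
Reagents that add atoms: none
Why: Negishi coupling of the α-iodo enone with the Reformatsky reagent forms the C5–C4 bond, oxidative addition of Pd(PPh3)4 to the activated C–I bond being expected to outpace addition of the zinc reagent to the hindered conjugated ketone.

Step 9
Reactants: 15 enone ester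
Product: 16 methyl 2-[(3R,4S,6R)-6-hydroxy-4-(TBS-oxy)-3-[3-(TBS-oxy)prop-1-en-2-yl]cyclohex-1-en-1-yl]acetate (C10 α-OH, cis to O8)
Conditions: NaBH4, CeCl3·7H2O, MeOH, −78 °C; used at once
Reagents that add atoms: none
Why: Luche 1,2-reduction delivers hydride axially to C10 on the face anti to the C8 silyloxy group (the sense known for 5-substituted cyclohexenones), giving the pseudo-equatorial C10 alcohol cis to O8, a relay centre that is oxidised again in step 11.

Step 10
Reactants: 16 allylic alcohol
Product: 17 α-epoxy alcohol (C5–C6 epoxide on the α face; C5 β-CH2CO2Me; C10 α-OH; C7 β side chain; C8 α-OTBS)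
Conditions: VO(acac)2 (cat.), t-BuOOH, CH2Cl2, 0 °C
Reagents that add atoms: tert-butyl hydroperoxide, SMILES CC(C)(C)OO
Why: VO(acac)2-catalysed hydroxyl-directed epoxidation transfers oxygen to C5=C6 on the face of the C10 hydroxyl, which is also the face away from the C7 side chain, so that O6 is set cis to O8 and trans to C7 and the acetate arm at C5 becomes β, while the silylated allylic alkene carries no free hydroxyl and is not epoxidised.

Step 11
Reactants: 17 epoxy alcohol
Product: 18 α,β-epoxy ketone (C10 ketone; C5–C6 α-epoxide; C5 β-CH2CO2Me)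
Conditions: DMP, NaHCO3, CH2Cl2, 0 °C to rt
Reagents that add atoms: none
Why: Dess–Martin oxidation converts the epoxy alcohol into the α,β-epoxy ketone under buffered conditions that leave the epoxide and the silyl ethers intact.

Step 12
Reactants: 18 epoxy ketone
Product: 19 β-hydroxy ketone (C10 ketone; C5 β-CH2CO2Me; C6 α-OH; C7 β side chain; C8 α-OTBS; all equatorial)
Conditions: SmI2, THF/MeOH, −90 °C
Reagents that add atoms: none
Why: SmI2 reduction of the α,β-epoxy ketone cleaves the Cα–O bond (C5–O) through the ketyl and keeps the C6–O bond with its configuration, and axial protonation of the enolate places the epimerisable C5 arm equatorial and trans to O6, which is also the thermodynamically preferred arrangement.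

Step 13
Reactants: 19 β-hydroxy ketone
Product: 20 all-equatorial ketone (C10 ketone; C5 β-CH2CO2Me; C6 α-OTES; C7 β-[3-(TBS-oxy)prop-1-en-2-yl]; C8 α-OTBS)
Conditions: TESCl, imidazole, DMF, 0 °C
Reagents that add atoms: triethylsilyl chloride, SMILES CC[Si](CC)(CC)Cl
Why: Silylation of the β-hydroxy ketone with the more labile triethylsilyl group differentiates O6 (later an ester) from O8 and prevents lactonisation or retro-aldol cleavage.

Step 14
Reactants: 20 ketone; 21 vinylmagnesium bromide
Product: 22 cis-fused γ-lactone (C10 α-vinyl and β-O acylated by C15; C4H2 on C5 β; C6 α-OTES; C7 β side chain; C8 α-OTBS)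
Conditions: CeCl3, THF, −78 °C; then 0 °C
Reagents that add atoms: none
Why: 1,2-Addition of the non-basic reagent CH2=CHCeCl2 to the ketone should follow the equatorial trajectory, since the axial one is screened by the axial hydrogens at C6 and C8 of the all-equatorial chair, and the resulting axial alkoxide (vinyl trans to the C5 arm) acylates itself on the neighbouring ester to the cis-fused γ-lactone, which masks the tertiary alcohol and activates C4.

Step 15
Reactants: 22 lactone; 23 methyl formate
Product: 25 (E)-α-(PMB-oxymethylene) lactone (C4=C3H–OPMB; PMB-oxy cis to C5), via sodium hydroxymethylene enolate 24 (not isolated)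
Conditions: NaH, THF, 0 °C to rt; then PMBCl, DMF, 0 °C to rt
Reagents that add atoms: 4-methoxybenzyl chloride, SMILES COc1ccc(CCl)cc1
Why: Claisen formylation of the lactone enolate followed by O-alkylation of the sodium hydroxymethylene enolate in DMF (the standard entry to β-alkoxy acrylates) should give the E enol ether with the alkoxy group anti to the lactone carbonyl and therefore cis to C5, C-alkylation being disfavoured because it would create a congested quaternary centre.

Step 16
Reactants: 25 enol ether lactone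
Product: 26 diol (C10 tertiary β-OH; C15 primary OH on the E enol-ether arm)
Conditions: i-Bu2AlH, CH2Cl2, −78 to 0 °C
Reagents that add atoms: none
Why: i-Bu2AlH reduces the vinylogous carbonate-type lactone by 1,2-hydride delivery to the allylic primary alcohol and releases the tertiary alcohol without touching the enol ether or its geometry.

Step 17
Reactants: 26 diol
Product: 27 trans-1-vinyl-2-alkenylcyclohexanol (C10 α-vinyl equatorial and β-OH axial; C5 β-[(E)-1-(PMB-oxy)-3-(TES-oxy)prop-1-en-2-yl]; C6 α-OTES; C7 β-[3-(TBS-oxy)prop-1-en-2-yl]; C8 α-OTBS)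
Conditions: TESCl, imidazole, CH2Cl2, −20 °C
Reagents that add atoms: triethylsilyl chloride, SMILES CC[Si](CC)(CC)Cl
Why: The primary allylic alcohol is silylated selectively because the tertiary C10 hydroxyl is too hindered to react with TESCl, which leaves it free for the rearrangement.

Step 18
Reactants: 27 trans-1-vinyl-2-alkenylcyclohexanol
Product: 29 ten-membered enol triflate (3R,6R,7R,8S; 1(10)Z by the triflate priority with C9 trans to C2; 4E), via potassium enolate 28 (not isolated)
Conditions: KN(SiMe3)2, 18-crown-6, THF, 0 °C to rt; then PhNTf2, −78 °C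
Reagents that add atoms: N-phenylbis(trifluoromethanesulfonimide), SMILES O=S(=O)(N(c1ccccc1)S(=O)(=O)C(F)(F)F)C(F)(F)F
Why: The crown-ether-separated potassium alkoxide undergoes a concerted, alkoxide-accelerated [3,3] sigmatropic shift (anionic oxy-Cope rearrangement) in which C2–C3 forms as C5–C10 breaks, and the ten-membered enolate 28 is O-sulfonylated cold. The closest known reaction is the anionic oxy-Cope ring expansion of trans-1,2-dialkenylcyclohexanols to (E,E)-cyclodeca-1,5-dienone enolates with in situ enolate trapping. The ten-membered ring is closed by the ring expansion itself: the new C2–C3 σ bond joins the termini of the two alkenyl arms through a chair transition state while the six-membered ring opens. The only new stereocentre, C3, is controlled by the E geometry of the enol ether, which places the ether oxygen axial at the bond-forming terminus of that chair and so gives 3R. The step needs chair over boat selectivity and a regiodefined enolate: the diequatorial vinyl and alkenyl groups on a cyclohexane whose other substituents are all equatorial keep the ring arms C9 and C6 equatorial in the chair and so make both new alkenes E in the ring sense, and the enolate is formed specifically toward C1 and trapped before it can equilibrate toward C9 and expel the C8 silyloxy group.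

Step 19
Reactants: 29 enol triflate; 30 methylmagnesium bromide
Product: 31 (1(10)E,4E)-germacradiene (C14 methyl on C10; 3R OPMB; C15 OTES; 6R OTES; 8S OTBS; C12 OTBS)
Conditions: Fe(acac)3 (cat.), THF/NMP, −30 °C
Reagents that add atoms: none
Why: Fe(acac)3-catalysed cross-coupling of the alkenyl triflate with the methyl Grignard reagent replaces C–OTf by C–CH3 with retention of alkene geometry, so that C9 and C2 stay trans and the 1(10)E alkene with C14 results.

Step 20
Reactants: 31 germacradiene
Product: 32 6,15-diol (O8 and O12 still TBS ethers; O3 PMB ether)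
Conditions: HF·pyridine, pyridine, THF, 0 °C
Reagents that add atoms: none
Why: Pyridine-buffered HF·pyridine cleaves the two triethylsilyl ethers much faster than the tert-butyldimethylsilyl ethers, freeing O6 and O15 only and avoiding acid strong enough to trigger transannular cyclisation of the 1,5-diene.

Step 21
Reactants: 32 6,15-diol; 33 3-methylbutanoic anhydride
Product: 34 6,15-bis(3-methylbutanoate)
Conditions: DMAP, Et3N, CH2Cl2, 0 °C to rt
Reagents that add atoms: none
Why: DMAP-catalysed acylation with the anhydride esterifies the primary allylic and the secondary allylic alcohol, installing both isovalerates in one operation.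

Step 22
Reactants: 34 diester
Product: 35 8,12-diol (2-methylene-1,4-diol; esters at O6 and O15; PMB ether at O3)
Conditions: HF·pyridine, THF/MeCN, rt
Reagents that add atoms: none
Why: Fluoride-mediated desilylation with HF·pyridine removes the two tert-butyldimethylsilyl ethers while the esters and the p-methoxybenzyl ether are stable to these conditions.

Step 23
Reactants: 35 8,12-diol
Product: 36 3-O-PMB ether of the target (trans-fused α-methylene-γ-lactone)
Conditions: MnO2, CH2Cl2, rt
Reagents that add atoms: none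
Why: MnO2 oxidises only the primary allylic C12 alcohol, the enal is captured by the C8 hydroxyl as a lactol and this is oxidised on to the α-methylene-γ-lactone (oxidative lactonisation of a 2-methylene-1,4-diol), which is trans-fused because C7 and C8 keep their configuration.

Step 24
Reactants: 36 PMB-protected lactone
Product: 37 CNP0317194.1, (3R,6R,7R,8S,1(10)E,4E)-3-hydroxy-6,15-bis(3-methylbutanoyloxy)germacra-1(10),4,11(13)-trien-12,8-olide
Conditions: DDQ, CH2Cl2/pH 7 buffer, 0 °C
Reagents that add atoms: none
Why: DDQ oxidises the p-methoxybenzyl ether by hydride abstraction and the oxocarbenium ion is hydrolysed in the buffered two-phase medium, freeing the C3 alcohol without affecting the esters, the α-methylene lactone or the 1,5-diene.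

**Compound list**

1 | methyl propiolate | C#CC(=O)OC | starting material
2 | acetic acid | CC(=O)O | starting material
3 | methyl (E)-3-acetoxyprop-2-enoate | CC(=O)O/C=C/C(=O)OC | intermediate
4 | (E)-1-methoxy-3-(trimethylsilyloxy)buta-1,3-diene | CO/C=C/C(=C)O[Si](C)(C)C | starting material
5 | racemic methyl (1R*,6S*)-6-acetoxy-2-methoxy-4-(trimethylsilyloxy)cyclohex-3-ene-1-carboxylate, both C2 epimers (SMILES shows the enantiomer carried on) | C[Si](C)(C)OC1=CC(OC)[C@H](C(=O)OC)[C@@H](OC(C)=O)C1 | intermediate
6 | (trimethylsilyl)methylmagnesium chloride | C[Si](C)(C)C[Mg]Cl | starting material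
7 | racemic 2-[(1R*,6S*)-6-hydroxy-2-methoxy-4-(trimethylsilyloxy)cyclohex-3-en-1-yl]-1,3-bis(trimethylsilyl)propan-2-ol (SMILES shows the enantiomer carried on) | C[Si](C)(C)OC1=CC(OC)[C@H](C(O)(C[Si](C)(C)C)C[Si](C)(C)C)[C@@H](O)C1 | intermediate
8 | racemic (4R*,5S*)-5-hydroxy-4-[3-(trimethylsilyl)prop-1-en-2-yl]cyclohex-2-en-1-one (SMILES shows the enantiomer carried on) | O=C1C[C@H](O)[C@@H](C(=C)C[Si](C)(C)C)C=C1 | intermediate
9 | (4R,5S)-5-hydroxy-4-[3-(trimethylsilyl)prop-1-en-2-yl]cyclohex-2-en-1-one | O=C1C[C@H](O)[C@@H](C(=C)C[Si](C)(C)C)C=C1 | intermediate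
10 | epoxysilane of 9: oxirane on the former allylsilane alkene, both oxirane epimers | O=C1C[C@H](O)[C@@H](C2(C[Si](C)(C)C)CO2)C=C1 | intermediate
11 | (4R,5S)-5-hydroxy-4-(3-hydroxyprop-1-en-2-yl)cyclohex-2-en-1-one | O=C1C[C@H](O)[C@@H](C(=C)CO)C=C1 | intermediate
12 | (4R,5S)-5-(TBS-oxy)-4-[3-(TBS-oxy)prop-1-en-2-yl]cyclohex-2-en-1-one | O=C1C[C@H](O[Si](C)(C)C(C)(C)C)[C@@H](C(=C)CO[Si](C)(C)C(C)(C)C)C=C1 | intermediate
13 | (4R,5S)-2-iodo-5-(TBS-oxy)-4-[3-(TBS-oxy)prop-1-en-2-yl]cyclohex-2-en-1-one | O=C1C[C@H](O[Si](C)(C)C(C)(C)C)[C@@H](C(=C)CO[Si](C)(C)C(C)(C)C)C=C1I | intermediate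
14 | methyl bromoacetate | COC(=O)CBr | starting material
15 | methyl 2-[(3R,4S)-6-oxo-4-(TBS-oxy)-3-[3-(TBS-oxy)prop-1-en-2-yl]cyclohex-1-en-1-yl]acetate | O=C1C[C@H](O[Si](C)(C)C(C)(C)C)[C@@H](C(=C)CO[Si](C)(C)C(C)(C)C)C=C1CC(=O)OC | intermediate
16 | methyl 2-[(3R,4S,6R)-6-hydroxy-4-(TBS-oxy)-3-[3-(TBS-oxy)prop-1-en-2-yl]cyclohex-1-en-1-yl]acetate (C10 α-OH) | O[C@@H]1C[C@H](O[Si](C)(C)C(C)(C)C)[C@@H](C(=C)CO[Si](C)(C)C(C)(C)C)C=C1CC(=O)OC | intermediate
17 | α-epoxy alcohol: C5–C6 α-epoxide, C5 β-CH2CO2Me, C10 α-OH, C7 β side chain, C8 α-OTBS | O[C@@H]1C[C@H](O[Si](C)(C)C(C)(C)C)[C@@H](C(=C)CO[Si](C)(C)C(C)(C)C)[C@@H]2O[C@]12CC(=O)OC | intermediate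
18 | α,β-epoxy ketone: C10 ketone, C5–C6 α-epoxide, C5 β-CH2CO2Me | O=C1C[C@H](O[Si](C)(C)C(C)(C)C)[C@@H](C(=C)CO[Si](C)(C)C(C)(C)C)[C@@H]2O[C@]12CC(=O)OC | intermediate
19 | β-hydroxy ketone: C5 β-CH2CO2Me, C6 α-OH, C7 β-[3-(TBS-oxy)prop-1-en-2-yl], C8 α-OTBS | O=C1C[C@H](O[Si](C)(C)C(C)(C)C)[C@@H](C(=C)CO[Si](C)(C)C(C)(C)C)[C@H](O)[C@H]1CC(=O)OC | intermediate
20 | all-equatorial ketone: C5 β-CH2CO2Me, C6 α-OTES, C7 β-[3-(TBS-oxy)prop-1-en-2-yl], C8 α-OTBS | O=C1C[C@H](O[Si](C)(C)C(C)(C)C)[C@@H](C(=C)CO[Si](C)(C)C(C)(C)C)[C@H](O[Si](CC)(CC)CC)[C@H]1CC(=O)OC | intermediate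
21 | vinylmagnesium bromide | C=C[Mg]Br | starting material
22 | cis-fused γ-lactone: C10 α-vinyl, O10 (β) acylated by C15, C6 α-OTES, C7 β side chain, C8 α-OTBS | C=C[C@]12C[C@H](O[Si](C)(C)C(C)(C)C)[C@@H](C(=C)CO[Si](C)(C)C(C)(C)C)[C@H](O[Si](CC)(CC)CC)[C@H]1CC(=O)O2 | intermediate
23 | methyl formate | COC=O | starting material
24 | sodium hydroxymethylene enolate of lactone 22 | C=C[C@]12C[C@H](O[Si](C)(C)C(C)(C)C)[C@@H](C(=C)CO[Si](C)(C)C(C)(C)C)[C@H](O[Si](CC)(CC)CC)[C@H]1/C(=C\[O-])C(=O)O2.[Na+] | intermediate
25 | (E)-α-(PMB-oxymethylene) lactone, PMB-oxy cis to C5 | C=C[C@]12C[C@H](O[Si](C)(C)C(C)(C)C)[C@@H](C(=C)CO[Si](C)(C)C(C)(C)C)[C@H](O[Si](CC)(CC)CC)[C@H]1/C(=C\OCc1ccc(OC)cc1)C(=O)O2 | intermediate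
26 | diol: C10 α-vinyl/β-OH, C5 β-[(E)-3-hydroxy-1-(PMB-oxy)prop-1-en-2-yl], C6 α-OTES, C7 β side chain, C8 α-OTBS | C=C[C@]1(O)C[C@H](O[Si](C)(C)C(C)(C)C)[C@@H](C(=C)CO[Si](C)(C)C(C)(C)C)[C@H](O[Si](CC)(CC)CC)[C@H]1/C(CO)=C\OCc1ccc(OC)cc1 | intermediate
27 | trans-1-vinyl-2-alkenylcyclohexanol: C10 α-vinyl (equatorial)/β-OH (axial), C5 β-[(E)-1-(PMB-oxy)-3-(TES-oxy)prop-1-en-2-yl], C6 α-OTES, C7 β-[3-(TBS-oxy)prop-1-en-2-yl], C8 α-OTBS | C=C[C@]1(O)C[C@H](O[Si](C)(C)C(C)(C)C)[C@@H](C(=C)CO[Si](C)(C)C(C)(C)C)[C@H](O[Si](CC)(CC)CC)[C@H]1/C(CO[Si](CC)(CC)CC)=C\OCc1ccc(OC)cc1 | intermediate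
28 | potassium enolate of the ring-expanded (3R,6R,7R,8S,4E)-cyclodec-4-enone, enolate toward C1 | C=C(CO[Si](C)(C)C(C)(C)C)[C@@H]1[C@@H](O[Si](C)(C)C(C)(C)C)C/C([O-])=C/C[C@@H](OCc2ccc(OC)cc2)/C(CO[Si](CC)(CC)CC)=C/[C@H]1O[Si](CC)(CC)CC.[K+] | intermediate
29 | ten-membered enol triflate (3R,6R,7R,8S; C9 trans to C2; 4E): C10 OTf, C3 OPMB, C15 OTES, C6 OTES, C8 OTBS, C12 OTBS | C=C(CO[Si](C)(C)C(C)(C)C)[C@@H]1[C@@H](O[Si](C)(C)C(C)(C)C)C/C(OS(=O)(=O)C(F)(F)F)=C/C[C@@H](OCc2ccc(OC)cc2)/C(CO[Si](CC)(CC)CC)=C/[C@H]1O[Si](CC)(CC)CC | intermediate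
30 | methylmagnesium bromide | C[Mg]Br | starting material
31 | (3R,6R,7R,8S,1(10)E,4E)-germacra-1(10),4,11(13)-triene: 3-OPMB, 6-OTES, 15-OTES, 8-OTBS, 12-OTBS | C=C(CO[Si](C)(C)C(C)(C)C)[C@@H]1[C@@H](O[Si](C)(C)C(C)(C)C)C/C(C)=C/C[C@@H](OCc2ccc(OC)cc2)/C(CO[Si](CC)(CC)CC)=C/[C@H]1O[Si](CC)(CC)CC | intermediate
32 | 6,15-diol of 31 (8-OTBS, 12-OTBS, 3-OPMB kept) | C=C(CO[Si](C)(C)C(C)(C)C)[C@@H]1[C@@H](O[Si](C)(C)C(C)(C)C)C/C(C)=C/C[C@@H](OCc2ccc(OC)cc2)/C(CO)=C/[C@H]1O | intermediate
33 | 3-methylbutanoic anhydride | CC(C)CC(=O)OC(=O)CC(C)C | starting material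
34 | 6,15-bis(3-methylbutanoate) with 8-OTBS, 12-OTBS, 3-OPMB | C=C(CO[Si](C)(C)C(C)(C)C)[C@@H]1[C@@H](O[Si](C)(C)C(C)(C)C)C/C(C)=C/C[C@@H](OCc2ccc(OC)cc2)/C(COC(=O)CC(C)C)=C/[C@H]1OC(=O)CC(C)C | intermediate
35 | 8,12-diol with 6,15-bis(3-methylbutanoate) and 3-OPMB | C=C(CO)[C@@H]1[C@@H](O)C/C(C)=C/C[C@@H](OCc2ccc(OC)cc2)/C(COC(=O)CC(C)C)=C/[C@H]1OC(=O)CC(C)C | intermediate
36 | 3-O-PMB ether of the target | C=C1C(=O)O[C@H]2C/C(C)=C/C[C@@H](OCc3ccc(OC)cc3)/C(COC(=O)CC(C)C)=C/[C@@H](OC(=O)CC(C)C)[C@H]12 | intermediate
37 | CNP0317194.1, (3R,6R,7R,8S,1(10)E,4E)-3-hydroxy-6,15-bis(3-methylbutanoyloxy)germacra-1(10),4,11(13)-trien-12,8-olide | C=C1C(=O)O[C@H]2C/C(C)=C/C[C@@H](O)/C(COC(=O)CC(C)C)=C/[C@@H](OC(=O)CC(C)C)[C@H]12 | target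

**Count and risks**

Total step count: 24. Longest linear sequence: 24 steps (steps 1 to 24, fully linear from methyl propiolate and acetic acid).

Steps most likely to fail:

Step 18 (key step). The sigmatropic shift may be slow because the ether oxygen must sit axial at the bond-forming terminus. The free potassium enolate could then equilibrate toward C9 before sulfonylation, with β-elimination of the C8 silyloxy group and erosion of alkene geometry. The fallback sets out from 27 and returns at 29. The alkoxide is rearranged as before but the enolate is quenched with Me3SiCl to the trimethylsilyl enol ether F1, which is isolated on base-washed silica. MeLi at −78 °C then regenerates the enolate regiospecifically, and PhNTf2 converts it into 29.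

Step 14. Facial selectivity of the carbonyl addition may be poor: axial attack would give the equatorial alcohol and hence a cis-dialkenyl arrangement that cannot rearrange through the required chair. The fallback sets out from 20 and returns at 22. Corey–Chaykovsky epoxidation with dimethylsulfoxonium methylide forms the equatorial C–C bond under reversible betaine formation and gives the spiro-epoxide F2 (oxygen axial). Excess dimethylsulfonium methylide opens it at the CH2 group and eliminates Me2S to the vinyl carbinol alkoxide, which lactonises to 22.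

Step 8. The zinc reagent may add to the enone carbonyl, or transmetalation may be sluggish, in competition with the cross-coupling. The fallback sets out from 13 and returns at 16. The iodo enone is reduced first (NaBH4, CeCl3·7H2O) to the 2-iodo allylic alcohol F3. The Negishi coupling with BrZnCH2CO2Me is then run on this carbonyl-free vinyl iodide, with one further equivalent for the hydroxyl, and gives 16 directly.

Further compounds
F1 | step 18 | trimethylsilyl enol ether of the ring-expanded ketone (C10 OSiMe3 in place of OTf, otherwise as 29) | C=C(CO[Si](C)(C)C(C)(C)C)[C@@H]1[C@@H](O[Si](C)(C)C(C)(C)C)C/C(O[Si](C)(C)C)=C/C[C@@H](OCc2ccc(OC)cc2)/C(CO[Si](CC)(CC)CC)=C/[C@H]1O[Si](CC)(CC)CC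
F2 | step 14 | C10 spiro-epoxide of ketone 20 (epoxide oxygen β and axial, CH2 α) | C1O[C@]12C[C@H](O[Si](C)(C)C(C)(C)C)[C@@H](C(=C)CO[Si](C)(C)C(C)(C)C)[C@H](O[Si](CC)(CC)CC)[C@H]2CC(=O)OC
F3 | step 8 | 2-iodo allylic alcohol from 13 (C10 α-OH) | O[C@@H]1C[C@H](O[Si](C)(C)C(C)(C)C)[C@@H](C(=C)CO[Si](C)(C)C(C)(C)C)C=C1I
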